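**Assumption:** the SMILES encodes (2R,3R)-flavan-3-ol 3-O-gallate with a 4'-OH only. That is (–)-epiafzelechin 3-O-gallate, with C2-aryl and C3-O cis. All phenols are carried as benzyl ethers and released in the last step.

## Retrosynthesis
1. The galloyl ester is removed first by disconnection to the tri-O-benzyl epiafzelechin (10) and tri-O-benzylgallic acid (11). Global hydrogenolysis then gives the target.
2. The cis-(2R,3R)-3-ol (10) is traced to racemic 2-aryl-chroman-3-one (9) by an asymmetric transfer hydrogenation with dynamic kinetic resolution (ATH-DKR). This is the new step, and it sets C2 and C3 together.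
3. Ketone 9 comes from flavene 7 by hydroboration/oxidation, then Dess–Martin oxidation.
4. Flavene 7 is made by annulating 3,5-bis(benzyloxy)phenol with 4-benzyloxycinnamaldehyde. The A ring comes from phloroglucinol and the B ring from the enal. The C ring is formed in this annulation, and the galloyl ester last.

## Route

**Step 1**
Reactants: 1 phloroglucinol; 2 benzyl bromide
Product: 3 3,5-bis(benzyloxy)phenol
Conditions: BnBr (2.0 equiv), K2CO3, acetone, reflux; chromatographic separation from the mono- and tri-benzyl ethers
Reagents that add atoms: BnBr, BrCc1ccccc1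
Why: Williamson O-alkylation of the phenol; the statistical mixture is accepted because the starting materials are cheap and 3 is the main isolable product.

**Step 2**
Reactants: 4 4-(benzyloxy)benzaldehyde; 5 (triphenylphosphoranylidene)acetaldehyde
Product: 6 (E)-4-(benzyloxy)cinnamaldehyde
Conditions: toluene, 80 °C
Reagents that add atoms: none (5 is the named reactant)
Why: Wittig olefination with a stabilized ylide gives the E-enal selectively; the benzyl ether is untouched.

**Step 3**
Reactants: 3 3,5-bis(benzyloxy)phenol; 6 (E)-4-(benzyloxy)cinnamaldehyde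
Product: 7 (±)-5,7-bis(benzyloxy)-2-(4-benzyloxyphenyl)-2H-chromene (flavene)
Conditions: PhB(OH)2 (1 equiv), AcOH (cat.), toluene, reflux, Dean–Stark
Reagents that add atoms: none (the boron is lost as boric acid)
Why: A phenyl borate ester of the phenol directs ortho hydroxyalkylation at the C–H between OH and OBn. Dehydration gives an o-quinone methide, which undergoes 6π-oxa-electrocyclization to the 2-aryl-2H-chromene; C2 is formed racemic.

**Step 4**
Reactants: 7 flavene
Product: 8 (±)-5,7,4'-tri-O-benzylflavan-3-ol (mainly 2,3-trans)
Conditions: BH3·THF, THF, 0 °C to rt; then 3 M NaOH, 30% H2O2, 0 °C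
Reagents that add atoms: hydrogen peroxide, OO (source of the C3–OH oxygen)
Why: Hydroboration/oxidation. Boron goes to C3 because C4 is hindered by the peri 5-OBn and carries the developing benzylic positive charge. Syn addition occurs anti to the 2-aryl group, so the 2,3-configuration of 8 is irrelevant: C3 is oxidized next and C2 is re-equilibrated in Step 6.

**Step 5**
Reactants: 8 flavan-3-ol
Product: 9 (±)-5,7-bis(benzyloxy)-2-(4-benzyloxyphenyl)chroman-3-one
Conditions: Dess–Martin periodinane, NaHCO3, CH2Cl2, 0 °C to rt
Reagents that add atoms: none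
Why: Mild oxidation of a secondary alcohol to the ketone. The C2 centre is now α to C=O, benzylic and α-oxygenated, hence epimerizable.

**Step 6**
Reactants: 9 racemic chroman-3-one
Product: 10 (2R,3R)-5,7,4'-tri-O-benzylepiafzelechin
Conditions: RuCl[(R,R)-TsDPEN](p-cymene) (2 mol%), HCO2H/Et3N (5:2), CH2Cl2, 35 °C, 24–48 h
Reagents that add atoms: none (only hydride and H+ from formate are delivered)
Why: Proposed new method: ATH-DKR of a 2-aryl-chroman-3-one, a cyclic α-aryl-α-aryloxy ketone, to give the cis-flavan-3-ol. The mechanism is fast enolization of C2, so the ketone epimerizes under the amine/formic acid buffer. The Noyori–Ikariya Ru–H transfers hydride through the outer-sphere six-membered transition state to the C=O face anti to the pseudoaxial 2-aryl group, which puts the new C3–OH cis to the aryl and funnels both ketone enantiomers into one (2R,3R) product. The closest known reaction is the Ru-TsDPEN ATH-DKR of α-substituted cyclic ketones and 3-substituted chromanones/flavanones. The catalyst enantiomer is assumed to give 3R; the mirror catalyst would give the enantiomer.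

**Step 7**
Reactants: 10 (2R,3R)-alcohol; 11 3,4,5-tris(benzyloxy)benzoic acid
Product: 12 (2R,3R)-5,7,4'-tri-O-benzylepiafzelechin 3-O-(3,4,5-tri-O-benzyl)gallate
Conditions: EDC·HCl, DMAP, CH2Cl2, 0 °C to rt
Reagents that add atoms: none beyond the numbered acid 11
Why: Steglich esterification of the secondary alcohol. The stereocentres are not touched because there is no acidic α-proton at C2 or C3.

**Step 8**
Reactants: 12 protected gallate ester
Product: 13 target, (–)-epiafzelechin 3-O-gallate
Conditions: H2 (1 atm), 20% Pd(OH)2/C, THF/MeOH, rt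
Reagents that add atoms: none (H2 only)
Why: Hydrogenolysis removes all six O-benzyl groups and leaves the aryl ester and both stereocentres intact.

## Compound list
1 | phloroglucinol | Oc1cc(O)cc(O)c1 | starting material
2 | benzyl bromide | BrCc1ccccc1 | starting material
3 | 3,5-bis(benzyloxy)phenol | Oc1cc(OCc2ccccc2)cc(OCc2ccccc2)c1 | intermediate
4 | 4-(benzyloxy)benzaldehyde | O=Cc1ccc(OCc2ccccc2)cc1 | starting material
5 | (triphenylphosphoranylidene)acetaldehyde | O=CC=P(c1ccccc1)(c1ccccc1)c1ccccc1 | starting material
6 | (E)-4-(benzyloxy)cinnamaldehyde | O=C/C=C/c1ccc(OCc2ccccc2)cc1 | intermediate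
7 | (±)-flavene, 5,7-bis(benzyloxy)-2-(4-benzyloxyphenyl)-2H-chromene | C1(c2ccc(OCc3ccccc3)cc2)C=Cc2c(OCc3ccccc3)cc(OCc3ccccc3)cc2O1 | intermediate (racemic)
8 | (±)-5,7,4'-tri-O-benzylflavan-3-ol (mainly trans) | OC1Cc2c(OCc3ccccc3)cc(OCc3ccccc3)cc2OC1c1ccc(OCc2ccccc2)cc1 | intermediate (diastereomer mixture)
9 | (±)-5,7-bis(benzyloxy)-2-(4-benzyloxyphenyl)chroman-3-one | O=C1Cc2c(OCc3ccccc3)cc(OCc3ccccc3)cc2OC1c1ccc(OCc2ccccc2)cc1 | intermediate (racemic)
10 | (2R,3R)-5,7,4'-tri-O-benzylepiafzelechin | O[C@@H]1Cc2c(OCc3ccccc3)cc(OCc3ccccc3)cc2O[C@@H]1c1ccc(OCc2ccccc2)cc1 | intermediate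
11 | 3,4,5-tris(benzyloxy)benzoic acid | OC(=O)c1cc(OCc2ccccc2)c(OCc2ccccc2)c(OCc2ccccc2)c1 | starting material
12 | protected gallate ester | O=C(O[C@@H]1Cc2c(OCc3ccccc3)cc(OCc3ccccc3)cc2O[C@@H]1c1ccc(OCc2ccccc2)cc1)c1cc(OCc2ccccc2)c(OCc2ccccc2)c(OCc2ccccc2)c1 | intermediate
13 | (–)-epiafzelechin 3-O-gallate (2R,3R) | O=C(O[C@@H]1Cc2c(O)cc(O)cc2O[C@@H]1c1ccc(O)cc1)c1cc(O)c(O)c(O)c1 | target

**Total steps:** 8.
**Longest linear sequence:** 7 (1 → 3 → 7 → 8 → 9 → 10 → 12 → 13).

## Three steps most likely to fail
1. **Step 6 (proposed new ATH-DKR).** Risks are slow racemization, trans-alcohol formation, or ketone decomposition under the acidic formate buffer.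
   *Fallback (known chemistry, different approach):* reduce (±)-9 with L-Selectride to the racemic cis-alcohol, then resolve it by lipase-catalysed acylation (or chiral preparative HPLC) to obtain 10.
2. **Step 4 (regioselective hydroboration).** The electron-rich flavene may give C4-boration (a flavan-4-ol) or ring-opening by β-aryloxy elimination.
   *Fallback:* oxidize 7 with DMDO and rearrange the epoxide with a Lewis acid (Meinwald rearrangement, C3-H shift to the C4 cation) to give ketone 9 directly, skipping 8.
3. **Step 3 (boronate-mediated chromene annulation).** The electron-rich phenol may alkylate at the para position or oligomerize.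
   *Fallback:* make 7 by the flavanone route. Claisen–Schmidt condensation of 2'-hydroxy-4',6'-bis(benzyloxy)acetophenone with 4 gives the chalcone, which cyclizes to the flavanone. NaBH4 reduction gives the flavan-4-ol, and acid-mediated dehydration gives flavene 7.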